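**Plan**

1. Retrosynthetic cuts, last to first: the three O–Si bonds; the C5=CH bond (back to a C5 benzyl group on a 2-silyloxyfuran); then, in one move, the ring bonds C2–C3 (lactone carbonyl carbon to carbinol-bearing carbon) and C4–C5 (aryl-bearing carbon to ylidene-bearing carbon); then the silicon tether and the carbinol–alkyne C–C bond.
2. Enabling feature: in the furanone ring O1 is flanked by C2 and C5, so O1/C2/C5 can arrive as O1/C5/C2 of an oxazole and C3=C4 as an alkyne. The carbinol oxygen on the C3 side chain stands 1,5 to the lactone carbonyl oxygen, so one iPr2Si unit can bridge both oxygens, making the oxazole–alkyne union intramolecular and fixing its orientation.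
3. Forward order: aryl alkyne, then (S)-propargylic alcohol; arylacetyl-alanine, then azlactone; silaketal tether; intramolecular oxazole–alkyne Diels–Alder/retro-Diels–Alder reaction (loss of MeCN), which closes the fully substituted furan ring (a silyl-masked butenolide) together with a temporary dioxasiline ring; bromination/dehydrobromination to the Z-ylidene butenolide; fluoride removal of the tether residue and the phenol protection.
4. Stereochemistry: the single stereocenter is set in step 3 by an (R)-BINOL/Ti(OiPr)4-controlled alkynylzinc addition, and its C–O and C–H bonds are never broken afterwards. The Z alkene comes from the elimination in step 10.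

Key step: step 9

Assumption: the Ti(OiPr)4/BINOL alkynylzinc addition to aromatic aldehydes is taken to follow its usual sense, (S)-BINOL giving Si-face attack; (R)-BINOL is therefore used for Re-face attack, which corresponds to the (S)-carbinol here.
Remark: TIPS = triisopropylsilyl; compounds 1, 4, 7 and 8 are commercial.

**Route**

Step 1
Reactants: 1 3-bromo-4-hydroxybenzaldehyde
Product: 2 3-bromo-4-(triisopropylsilyloxy)benzaldehyde
Conditions: TIPSCl, imidazole, DMF, rt
Reagents that add atoms: triisopropylsilyl chloride, CC(C)[Si](Cl)(C(C)C)C(C)C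
Why: Standard phenol silylation; the TIPS ether should survive the later base, organozinc, heat and NBS steps and leave with fluoride at the end.

Step 2
Reactants: 2 3-bromo-4-(triisopropylsilyloxy)benzaldehyde
Product: 3 (2-bromo-4-ethynylphenoxy)triisopropylsilane
Conditions: TMSCHN2, LiN(iPr)2, THF, −78 °C; then 2, −78 °C to rt
Reagents that add atoms: trimethylsilyldiazomethane, C[Si](C)(C)C=[N+]=[N-]
Why: Colvin rearrangement (addition of lithiated TMS-diazomethane, loss of Me3SiOLi and N2, 1,2-shift in the alkylidene carbene) should give the terminal alkyne; the base is consumed before the aryl bromide is added, and the carbonate/methanol medium that could cleave the activated aryl silyl ether is avoided.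

Step 3
Reactants: 3 (2-bromo-4-ethynylphenoxy)triisopropylsilane (2 equiv, excess recovered); 4 3,5-dibromo-4-methoxybenzaldehyde
Product: 6 (S)-1-(3,5-dibromo-4-methoxyphenyl)-3-[3-bromo-4-(triisopropylsilyloxy)phenyl]prop-2-yn-1-ol, via ethyl alkynylzinc 5 (not isolated)
Conditions: 3, Et2Zn, PhMe, reflux; then (R)-BINOL (20 mol %), Ti(OiPr)4 (50 mol %), CH2Cl2, rt; then 4, rt
Reagents that add atoms: none
Why: Catalytic asymmetric alkynylzinc addition to an aromatic aldehyde, in which the titanium BINOLate should direct the alkynyl group to the Re face and so set the (S)-carbinol; aryl bromides and the silyl ether are inert to organozinc reagents.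

Step 4
Reactants: 7 (3-bromo-4-hydroxyphenyl)acetic acid; 8 L-alanine tert-butyl ester hydrochloride
Product: 9 tert-butyl N-[(3-bromo-4-hydroxyphenyl)acetyl]-L-alaninate
Conditions: EDC·HCl, HOBt, iPr2NEt, CH2Cl2, 0 °C to rt
Reagents that add atoms: none
Why: Carbodiimide amide coupling through the HOBt ester, in which the amine should outcompete the unprotected, weakly nucleophilic bromophenol.

Step 5
Reactants: 9 tert-butyl N-[(3-bromo-4-hydroxyphenyl)acetyl]-L-alaninate
Product: 10 tert-butyl N-{[3-bromo-4-(triisopropylsilyloxy)phenyl]acetyl}-L-alaninate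
Conditions: TIPSCl, imidazole, DMF, rt
Reagents that add atoms: triisopropylsilyl chloride, CC(C)[Si](Cl)(C(C)C)C(C)C
Why: Standard phenol silylation; the secondary amide and the tert-butyl ester do not react.

Step 6
Reactants: 10 tert-butyl N-{[3-bromo-4-(triisopropylsilyloxy)phenyl]acetyl}-L-alaninate
Product: 11 N-{[3-bromo-4-(triisopropylsilyloxy)phenyl]acetyl}-L-alanine
Conditions: TFA, CH2Cl2, 0 °C to rt
Reagents that add atoms: none
Why: Acidolysis of the tert-butyl ester with loss of isobutene; a hindered aryl TIPS ether should tolerate TFA.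

Step 7
Reactants: 11 N-{[3-bromo-4-(triisopropylsilyloxy)phenyl]acetyl}-L-alanine
Product: 12 2-[3-bromo-4-(triisopropylsilyloxy)benzyl]-4-methyl-1,3-oxazol-5(4H)-one
Conditions: EDC·HCl, CH2Cl2, 0 °C; cold aqueous wash, used crude
Reagents that add atoms: none
Why: Carbodiimide cyclodehydration of an N-acyl amino acid to the azlactone; loss of configuration at C4 is irrelevant because this carbon leaves as acetonitrile in step 9.

Step 8
Reactants: 6 (S)-propargylic alcohol; 12 azlactone
Product: 14 diisopropylsilylene diether joining the carbinol oxygen of 6 to O5 of 2-[3-bromo-4-(triisopropylsilyloxy)benzyl]-4-methyl-1,3-oxazol-5-ol, via chlorosilyl ether 13 (not isolated)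
Conditions: iPr2SiCl2 (1.05 equiv), Et3N, DMAP (cat.), CH2Cl2, 0 °C; then 12, Et3N, 0 °C to rt; filtration under argon, no chromatography
Reagents that add atoms: dichlorodiisopropylsilane, CC(C)[Si](Cl)(Cl)C(C)C
Why: Stepwise silaketal formation, in which the hindered dichlorosilane should stop at the monoalkoxychlorosilane and the azlactone, deprotonated at C4 by Et3N to the aromatic oxazol-5-olate, should be silylated at oxygen (silyl enol ether formation); only the O–H bond of the stereocenter reacts.

Step 9
Reactants: 14 silaketal-tethered 5-silyloxyoxazole–alkyne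
Product: 16 (S)-4-(3,5-dibromo-4-methoxyphenyl)-2,2-diisopropyl-5-[3-bromo-4-(triisopropylsilyloxy)phenyl]-6-[3-bromo-4-(triisopropylsilyloxy)benzyl]-4H-furo[2,3-d][1,3,2]dioxasiline, via oxa-aza-bicyclic cycloadduct 15 (not isolated)
Conditions: o-xylene (0.01 M), iPr2NEt (0.2 equiv), 140 °C, sealed tube, argon; used crude
Reagents that add atoms: none
Why: Proposed new method: the 5-silyloxyoxazole of 14 is an electron-rich 2-azadiene whose termini C2 and C5 flank the ring oxygen, and the silaketal holds the aryl alkyne over them, so a thermal intramolecular [4+2] cycloaddition should give the 7-oxa-2-azabicyclo[2.2.1]heptadiene 15, which loses acetonitrile (the N3–C4 bridge) by retro-[4+2] and thereby forms the lactone-carbonyl-carbon-to-C3 bond and the C4-to-C5 bond of the future butenolide in one operation. The closest known reaction type is the intramolecular Diels–Alder/retro-Diels–Alder reaction of 5-alkoxyoxazoles carrying an alkyne on a carbon chain, which gives 2-alkoxyfurans as butenolide precursors; new here are the 5-silyloxy group and the O–Si–O link, which should raise the diene HOMO without changing the mechanism. The furan ring is closed by concerted cycloaddition across oxazole C2/C5 followed by cycloreversion (a formal (3+2) union of the C–O–C unit with the alkyne), and the six-membered 1,3,2-dioxasiline ring is closed in the same cycloaddition in the fused mode, the tether being attached at the diene terminus C5 and at the propargylic carbon. No lasting stereocenter is created: the two bridgehead centers of 15 vanish on aromatization, and the carbinol center from step 3 is not involved. The step needs regioselectivity (silyloxy-bearing C5 to the propargylic alkyne carbon, C2 to the aryl-bearing carbon), which the four-atom tether secures because the opposite orientation would require a bridged transition state, and it needs reactivity toward an unactivated alkyne, which intramolecularity and the donor oxygen at C5 should provide. The amine buffer and dilution are there to suppress acid-promoted ionization of the furylic C–O bond and intermolecular silyl transfer.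

Step 10
Reactants: 16 bicyclic 2-silyloxyfuran
Product: 19 (Z)-5-[3-bromo-4-(triisopropylsilyloxy)benzylidene]-4-[3-bromo-4-(triisopropylsilyloxy)phenyl]-3-{(S)-(3,5-dibromo-4-methoxyphenyl)[hydroxy(diisopropyl)silyloxy]methyl}furan-2(5H)-one, via bromolactone 17 (not isolated), via N-silylsuccinimide ylidene lactone 18 (not isolated)
Conditions: NBS, THF, −78 °C; then DBU, −78 to 0 °C; aq. NaHCO3 work-up
Reagents that add atoms: water, O; N-bromosuccinimide, O=C1CCC(=O)N1Br (its atoms stay only in 17 and 18)
Why: Electrophilic bromination of the 2-silyloxyfuran at C5 (silicon passing to the succinimide nitrogen) followed by E2 loss of HBr toward the only β-hydrogens, those of the benzyl group, is the known bromination/dehydrobromination route to 5-ylidene butenolides; the Z isomer should prevail because it keeps the ylidene aryl away from the C4 aryl, and aqueous work-up hydrolyzes the Si–N bond to the silanol.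

Step 11
Reactants: 19 silyl-protected ylidene butenolide
Product: 20 (Z)-5-(3-bromo-4-hydroxybenzylidene)-4-(3-bromo-4-hydroxyphenyl)-3-[(S)-(3,5-dibromo-4-methoxyphenyl)(hydroxy)methyl]furan-2(5H)-one
Conditions: TBAF, AcOH (1:1), THF, 0 °C
Reagents that add atoms: none
Why: Fluoride should cleave both aryl silyl ethers and the alkoxysilanol through pentacoordinate silicon, while acetic acid buffers the phenoxides so that the ylidene lactone is not opened or isomerized; the C–O bond of the stereocenter is not broken.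

**Compound list**

1 | 3-bromo-4-hydroxybenzaldehyde | O=Cc1ccc(O)c(Br)c1 | starting material
2 | 3-bromo-4-(triisopropylsilyloxy)benzaldehyde | O=Cc1ccc(O[Si](C(C)C)(C(C)C)C(C)C)c(Br)c1 | intermediate
3 | (2-bromo-4-ethynylphenoxy)triisopropylsilane | C#Cc1ccc(O[Si](C(C)C)(C(C)C)C(C)C)c(Br)c1 | intermediate
4 | 3,5-dibromo-4-methoxybenzaldehyde | COc1c(Br)cc(C=O)cc1Br | starting material
5 | ethyl{[3-bromo-4-(triisopropylsilyloxy)phenyl]ethynyl}zinc (not isolated) | CC[Zn]C#Cc1ccc(O[Si](C(C)C)(C(C)C)C(C)C)c(Br)c1 | intermediate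
6 | (S)-1-(3,5-dibromo-4-methoxyphenyl)-3-[3-bromo-4-(triisopropylsilyloxy)phenyl]prop-2-yn-1-ol | COc1c(Br)cc([C@H](O)C#Cc2ccc(O[Si](C(C)C)(C(C)C)C(C)C)c(Br)c2)cc1Br | intermediate
7 | (3-bromo-4-hydroxyphenyl)acetic acid | OC(=O)Cc1ccc(O)c(Br)c1 | starting material
8 | L-alanine tert-butyl ester hydrochloride | C[C@H](N)C(=O)OC(C)(C)C.Cl | starting material
9 | tert-butyl N-[(3-bromo-4-hydroxyphenyl)acetyl]-L-alaninate | C[C@H](NC(=O)Cc1ccc(O)c(Br)c1)C(=O)OC(C)(C)C | intermediate
10 | tert-butyl N-{[3-bromo-4-(triisopropylsilyloxy)phenyl]acetyl}-L-alaninate | C[C@H](NC(=O)Cc1ccc(O[Si](C(C)C)(C(C)C)C(C)C)c(Br)c1)C(=O)OC(C)(C)C | intermediate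
11 | N-{[3-bromo-4-(triisopropylsilyloxy)phenyl]acetyl}-L-alanine | C[C@H](NC(=O)Cc1ccc(O[Si](C(C)C)(C(C)C)C(C)C)c(Br)c1)C(=O)O | intermediate
12 | 2-[3-bromo-4-(triisopropylsilyloxy)benzyl]-4-methyl-1,3-oxazol-5(4H)-one (C4 configurationally labile, used as the racemate) | CC1N=C(Cc2ccc(O[Si](C(C)C)(C(C)C)C(C)C)c(Br)c2)OC1=O | intermediate
13 | chloro(diisopropyl)silyl ether of 6, (S) (not isolated) | COc1c(Br)cc([C@H](O[Si](Cl)(C(C)C)C(C)C)C#Cc2ccc(O[Si](C(C)C)(C(C)C)C(C)C)c(Br)c2)cc1Br | intermediate
14 | 5-{[(S)-1-(3,5-dibromo-4-methoxyphenyl)-3-(3-bromo-4-triisopropylsilyloxyphenyl)prop-2-yn-1-yloxy]diisopropylsilyloxy}-2-[3-bromo-4-(triisopropylsilyloxy)benzyl]-4-methyl-1,3-oxazole | COc1c(Br)cc([C@H](O[Si](C(C)C)(C(C)C)Oc2oc(Cc3ccc(O[Si](C(C)C)(C(C)C)C(C)C)c(Br)c3)nc2C)C#Cc2ccc(O[Si](C(C)C)(C(C)C)C(C)C)c(Br)c2)cc1Br | intermediate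
15 | 7-oxa-2-azabicyclo[2.2.1]hepta-2,5-diene cycloadduct fused to the 1,3,2-dioxasiline ring, (S) at the carbinol carbon, either bridgehead diastereomer (not isolated) | COc1c(Br)cc([C@@H]2O[Si](C(C)C)(C(C)C)OC34OC(Cc5ccc(O[Si](C(C)C)(C(C)C)C(C)C)c(Br)c5)(N=C3C)C(c3ccc(O[Si](C(C)C)(C(C)C)C(C)C)c(Br)c3)=C24)cc1Br | intermediate
16 | (S)-4-(3,5-dibromo-4-methoxyphenyl)-2,2-diisopropyl-5-[3-bromo-4-(triisopropylsilyloxy)phenyl]-6-[3-bromo-4-(triisopropylsilyloxy)benzyl]-4H-furo[2,3-d][1,3,2]dioxasiline | COc1c(Br)cc([C@@H]2O[Si](C(C)C)(C(C)C)Oc3oc(Cc4ccc(O[Si](C(C)C)(C(C)C)C(C)C)c(Br)c4)c(-c4ccc(O[Si](C(C)C)(C(C)C)C(C)C)c(Br)c4)c23)cc1Br | intermediate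
17 | 5-bromo-5-[3-bromo-4-(triisopropylsilyloxy)benzyl]-4-[3-bromo-4-(triisopropylsilyloxy)phenyl]-3-{(S)-(3,5-dibromo-4-methoxyphenyl)[diisopropyl(succinimido)silyloxy]methyl}furan-2(5H)-one, C5 epimers (not isolated) | COc1c(Br)cc([C@H](O[Si](C(C)C)(C(C)C)N2C(=O)CCC2=O)C2=C(c3ccc(O[Si](C(C)C)(C(C)C)C(C)C)c(Br)c3)C(Br)(Cc3ccc(O[Si](C(C)C)(C(C)C)C(C)C)c(Br)c3)OC2=O)cc1Br | intermediate
18 | (Z)-5-[3-bromo-4-(triisopropylsilyloxy)benzylidene]-4-[3-bromo-4-(triisopropylsilyloxy)phenyl]-3-{(S)-(3,5-dibromo-4-methoxyphenyl)[diisopropyl(succinimido)silyloxy]methyl}furan-2(5H)-one (not isolated) | COc1c(Br)cc([C@H](O[Si](C(C)C)(C(C)C)N2C(=O)CCC2=O)C2=C(c3ccc(O[Si](C(C)C)(C(C)C)C(C)C)c(Br)c3)/C(=C/c3ccc(O[Si](C(C)C)(C(C)C)C(C)C)c(Br)c3)OC2=O)cc1Br | intermediate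
19 | (Z)-5-[3-bromo-4-(triisopropylsilyloxy)benzylidene]-4-[3-bromo-4-(triisopropylsilyloxy)phenyl]-3-{(S)-(3,5-dibromo-4-methoxyphenyl)[hydroxy(diisopropyl)silyloxy]methyl}furan-2(5H)-one | COc1c(Br)cc([C@H](O[Si](O)(C(C)C)C(C)C)C2=C(c3ccc(O[Si](C(C)C)(C(C)C)C(C)C)c(Br)c3)/C(=C/c3ccc(O[Si](C(C)C)(C(C)C)C(C)C)c(Br)c3)OC2=O)cc1Br | intermediate
20 | (Z)-5-(3-bromo-4-hydroxybenzylidene)-4-(3-bromo-4-hydroxyphenyl)-3-[(S)-(3,5-dibromo-4-methoxyphenyl)(hydroxy)methyl]furan-2(5H)-one | COc1c(Br)cc([C@H](O)C2=C(c3ccc(O)c(Br)c3)/C(=C/c3ccc(O)c(Br)c3)OC2=O)cc1Br | target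

**Summary**

Total step count: 11. Longest linear sequence: 8 steps (steps 4, 5, 6, 7, 8, 9, 10, 11).

Steps most likely to fail:

Step 9. The cycloaddition may not start below the temperature at which the silyloxyoxazole loses its silyl group or transfers it between molecules, and the furylic C–O bond of the product may ionize and erode the stereocenter. The fallback gives up the tether and uses known intermolecular chemistry, setting out from 6. Oxidation with MnO2 in CH2Cl2 should give the ynone 1-(3,5-dibromo-4-methoxyphenyl)-3-[3-bromo-4-(triisopropylsilyloxy)phenyl]prop-2-yn-1-one F1. Heating F1 with commercial 5-ethoxy-4-methyloxazole (CCOc1ocnc1C) in toluene at 110 °C is the known Diels–Alder/retro-Diels–Alder reaction of 5-alkoxyoxazoles with acetylenic carbonyl dienophiles. By the polarization of both partners the acyl-bearing alkyne carbon should join the ethoxy-bearing C5, giving the 2-ethoxy-3-aroyl-4-arylfuran F2 with loss of acetonitrile. Aqueous HCl in THF should hydrolyze the ethoxyfuran to the 3-aroyl-4-aryl-furan-2(5H)-one F3. Vinylogous aldol condensation of F3 with aldehyde 2 (TBSOTf, iPr2NEt, CH2Cl2; then DBU) should give the (Z)-ylidene ketone F4. Corey–Bakshi–Shibata reduction with Me-CBS (the enantiomer chosen for the required face) and catecholborane should then give the (S)-carbinol bis(silyl ether) F5; it is assumed that the twisted, doubly flanked butenolide carbon acts as the large group, and the sense of induction would have to be verified. F5 is desilylated under the conditions of step 11, so the fallback comes back to the route at 20.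

Step 8. Silylation of the oxazolate may go to carbon, the azlactone may condense with itself under base, or the Si–O–oxazole bond may hydrolyze during handling. The fallback forms the Si–O bond at the carboxylic acid stage and closes the oxazole afterwards, setting out from 11 and 6. The chlorosilane 13 (from 6 as in step 8) is treated with acid 11 and Et3N, where only the carboxylate oxygen can bind silicon, to give the acyloxy(alkoxy)diisopropylsilane (silyl ester) F6. Cyclodehydration of this N-acyl amino ester (Ph3P, I2, Et3N, CH2Cl2; Robinson–Gabriel-type closure) should give the 5-silyloxyoxazole, so the fallback comes back to the route at 14.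

Step 10. Bromination may occur at C3 instead of C5, the tertiary bromide may solvolyze before elimination, or the elimination may give an E/Z mixture. The fallback replaces halogenation/E2 by selenoxide syn-elimination, setting out from 16. PhSeCl in THF at −78 °C, followed by aqueous work-up, should give the 5-benzyl-5-(phenylselanyl)butenolide silanol F7. H2O2 and pyridine in CH2Cl2 at 0 °C should then oxidize it to the selenoxide, which can only eliminate toward the benzylic hydrogens. Any E isomer is equilibrated to Z with catalytic I2 in light, and the fallback comes back to the route at 19.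

**Further compounds**

F1 | step 9 | 1-(3,5-dibromo-4-methoxyphenyl)-3-[3-bromo-4-(triisopropylsilyloxy)phenyl]prop-2-yn-1-one | COc1c(Br)cc(C(=O)C#Cc2ccc(O[Si](C(C)C)(C(C)C)C(C)C)c(Br)c2)cc1Br
F2 | step 9 | (3,5-dibromo-4-methoxyphenyl){4-[3-bromo-4-(triisopropylsilyloxy)phenyl]-2-ethoxyfuran-3-yl}methanone | CCOc1occ(-c2ccc(O[Si](C(C)C)(C(C)C)C(C)C)c(Br)c2)c1C(=O)c1cc(Br)c(OC)c(Br)c1
F3 | step 9 | 3-(3,5-dibromo-4-methoxybenzoyl)-4-[3-bromo-4-(triisopropylsilyloxy)phenyl]furan-2(5H)-one | COc1c(Br)cc(C(=O)C2=C(c3ccc(O[Si](C(C)C)(C(C)C)C(C)C)c(Br)c3)COC2=O)cc1Br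
F4 | step 9 | (Z)-3-(3,5-dibromo-4-methoxybenzoyl)-5-[3-bromo-4-(triisopropylsilyloxy)benzylidene]-4-[3-bromo-4-(triisopropylsilyloxy)phenyl]furan-2(5H)-one | COc1c(Br)cc(C(=O)C2=C(c3ccc(O[Si](C(C)C)(C(C)C)C(C)C)c(Br)c3)/C(=C/c3ccc(O[Si](C(C)C)(C(C)C)C(C)C)c(Br)c3)OC2=O)cc1Br
F5 | step 9 | (Z)-5-[3-bromo-4-(triisopropylsilyloxy)benzylidene]-4-[3-bromo-4-(triisopropylsilyloxy)phenyl]-3-[(S)-(3,5-dibromo-4-methoxyphenyl)(hydroxy)methyl]furan-2(5H)-one | COc1c(Br)cc([C@H](O)C2=C(c3ccc(O[Si](C(C)C)(C(C)C)C(C)C)c(Br)c3)/C(=C/c3ccc(O[Si](C(C)C)(C(C)C)C(C)C)c(Br)c3)OC2=O)cc1Br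
F6 | step 8 | {[(S)-1-(3,5-dibromo-4-methoxyphenyl)-3-(3-bromo-4-triisopropylsilyloxyphenyl)prop-2-yn-1-yl]oxy}diisopropylsilyl N-{[3-bromo-4-(triisopropylsilyloxy)phenyl]acetyl}-L-alaninate | COc1c(Br)cc([C@H](O[Si](C(C)C)(C(C)C)OC(=O)[C@H](C)NC(=O)Cc2ccc(O[Si](C(C)C)(C(C)C)C(C)C)c(Br)c2)C#Cc2ccc(O[Si](C(C)C)(C(C)C)C(C)C)c(Br)c2)cc1Br
F7 | step 10 | 5-[3-bromo-4-(triisopropylsilyloxy)benzyl]-4-[3-bromo-4-(triisopropylsilyloxy)phenyl]-3-{(S)-(3,5-dibromo-4-methoxyphenyl)[hydroxy(diisopropyl)silyloxy]methyl}-5-(phenylselanyl)furan-2(5H)-one, C5 epimers | COc1c(Br)cc([C@H](O[Si](O)(C(C)C)C(C)C)C2=C(c3ccc(O[Si](C(C)C)(C(C)C)C(C)C)c(Br)c3)C([Se]c3ccccc3)(Cc3ccc(O[Si](C(C)C)(C(C)C)C(C)C)c(Br)c3)OC2=O)cc1Br
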